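(Its constants belong to no real substance; no experiment stands behind them.)

Start with the easy step: the substrate falls apart by itself into an intermediate, first order, with a time constant you can read off the list below.

| setting | Thursday's | Wednesday's | Sunday's | Monday's |
|---|---|---|---|---|
| substrate | 0.067 M (fed, over 30 s) | 0.067 M | 0.067 M | 0.067 M |
| second nucleophile | 0.0536 M | 0.0536 M | 0.0536 M | 0.0536 M (fed, over 30 s) |
| solid first nucleophile | 0.134 M | 0.134 M | 0.134 M | 0.134 M |
| time | 80 s | 80 s | 80 s | 80 s |
| remark | the addition at −15 °C, then warmed to 5 °C; the feed brings no volume worth counting | everything together at the start | everything together at the start at −15 °C, warmed to 5 °C at 30 s | all else is in the flask from the start; the feed brings no volume worth counting |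
| temperature |  | 5 °C |  | 5 °C |

    substrate → intermediate (k1 = 0.034 s⁻¹, Ea1 = 72.0 kJ mol⁻¹)
    first nucleophile + intermediate → target (k2 = 610 L mol⁻¹ s⁻¹, Ea2 = 38.0 kJ mol⁻¹)
    second nucleophile + intermediate → other capture product (k3 = 920 L mol⁻¹ s⁻¹, Ea3 = 40.0 kJ mol⁻¹)
    intermediate → solvolysis product (k4 = 9.6 s⁻¹, Ea4 = 62.0 kJ mol⁻¹)
    second nucleophile ⇌ dormant form (K5 = 1.4, k5 = 0.0058 s⁻¹, Ea5 = 74.0 kJ mol⁻¹, ΔH5 = −21.0 kJ mol⁻¹)
    substrate + target → side product (k6 = 0.46 L mol⁻¹ s⁻¹, Ea6 = 54.0 kJ mol⁻¹)
    solid first nucleophile ⇌ first nucleophile, rate k7*(cs7 - [first nucleophile]) while solid is left; crystals form when [first nucleophile] > cs7 (cs7 = 6.8 mM, k7 = 0.10 s⁻¹)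
    (constants at 5 °C)

- a species is counted by the substrate in it: one side product counts as two
- given per volume of solution although it is solid: solid first nucleophile
- the list of constants is for 5 °C, to be carried to other temperatures by the activation energies and enthalpies
- at the start none of the solid first nucleophile is in solution

- the flask with the highest amount of solvolysis product, in percent of the substrate charged ("all alike" if they lie within 1.5 percentage points) (Thursday's / Wednesday's / Sunday's / Monday's / all alike)
- final solvolysis product, as a percentage of the substrate charged, in Thursday's
- final solvolysis product, as a percentage of the substrate charged, in Wednesday's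
- final solvolysis product, as a percentage of the substrate charged, in Sunday's
- final solvolysis product, as a percentage of the substrate charged, in Monday's

Two numbers seem not to fit. In Monday's flask the second nucleophile is fed for 30 s, just 37.5 % of the run, which sounds like a brief start-up. Yet the fraction of substrate left by then, reckoned from its first-order decay alone, is 36.1 %, about a third. They fit once you change clocks: the substrate's time constant, 29.4 s, is about as long as the feed. So by this reckoning 63.9 % of the substrate has turned into intermediate before Monday's feed ends.

Even with nothing to catch it, the intermediate lasts 0.104 s, far shorter than that, so each portion splits at once by the concentrations of that moment. Capture is pseudo-first-order, its constant times c(second nucleophile). My carried quantity is the break-even concentration 10.4 mM, the solvolysis constant over the capture constant: at that c(second nucleophile) capture and solvolysis run level. The first nucleophile, at its solubility, counts as a further 4.51 mM. The leak share is then the break-even concentration over the sum of these two and c(second nucleophile). With the whole charge of second nucleophile in solution and the first nucleophile at its solubility, it is 15.2 %. With half the charge, which is what Monday's feed has delivered midway, it is 25.0 %. Even that looks too kind for Monday's: by my reckoning 0.0428 M of substrate turns over during a feed of 0.0536 M, and capture uses up what is fed. My reckoning puts Monday's above Wednesday's and stops there; I did not carry it to the cold flasks.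

The forecast names Monday's, with 20.8 % for Thursday's, 26 % for Wednesday's, 20.3 % for Sunday's and 36.5 % for Monday's, on the ground that “feeding that nucleophile in Monday's leaves the early intermediate poorly trapped”.

The simulation gives 20.3 %, 25.8 %, 20.2 % and 36.9 % in that order, so Monday's stands highest, and each value lies inside the forecast's range.

Monday's ends with 27.8 % of its own charge of second nucleophile still free, against 13.9 % in Wednesday's, and yet with more solvolysis product. With the mean c(second nucleophile) over the first 30.0 s, 0.0162 M in Monday's and 0.0317 M in Wednesday's, and the first nucleophile still counted at its solubility, the leak share is 33.5 % for Monday's and 22.4 % for Wednesday's. Remove the low solubility of the first nucleophile and the gap between Monday's and Sunday's shrinks from 17 percentage points to 2.1 points, the largest single effect.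

In the neighbour of Sunday's with 0.21 M of second nucleophile, the leak share at that charge, with the constants at 5 °C and the first nucleophile at its solubility, is 4.64 % of what passes through the intermediate. That flask ends with solvolysis product at 4.68 % of the substrate charged, and 16.4 % of the substrate is still unreacted.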